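**Retrosynthetic overview**

1. The strategy rests on C2 of the dihydrofuran ring, which carries the ring oxygen O1 and a 1-carbonylvinyl group, next to the benzylic carbinol C3 that sits ortho to O1 on the benzene ring. C2 is read as the carbon of an acrylate-derived allylic sulfonium ylide, and C3–C3a–C7a–O1 as a salicylaldehyde.
2. Key disconnection (formal [4+1]): C2–C3 by ylide addition to the aldehyde, then O1–C2 by attack of the phenol oxygen on C2. This closes the dihydrofuran ring, the only ring made (the benzene ring is bought), and sets C2 and C3.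
3. The phenol is carried as a silyl ether while the ylide adds, because a free phenoxide would be O-allylated by the 2-(methoxycarbonyl)allyl sulfonium salt. Fluoride releases it in the same flask once the oxirane has formed.
4. Before: the salicylaldehyde comes from 4-hydroxyacetophenone (CBS reduction sets the side-chain carbinol, then ortho-formylation). The (2S,5S)-2,5-dimethylthiolane comes from (2R,5R)-hexane-2,5-diol and is S-alkylated with methyl 2-(bromomethyl)acrylate.
5. After: ester to enal by reduction and selective oxidation, C3 acetate, desilylation, tiglate.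

Key step: step 10

Assumption: the sense of induction known for benzyl and 2-methylallyl ylides of 2,5-dimethylthiolane is taken to hold for the 2-(methoxycarbonyl)allyl ylide. On that model the (2S,5S)-sulfide leads to the (2S,3R) series; if the first run shows the opposite sense, the (2R,5R)-sulfide from (2S,5S)-hexane-2,5-diol is used in the same steps.

**Route**

Step 1
Reactants: 1 4-hydroxyacetophenone
Product: 2 1-[4-(tert-butyldimethylsilyloxy)phenyl]ethan-1-one
Conditions: TBSCl, imidazole, DMF, rt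
Reagents that add atoms: tert-butyldimethylsilyl chloride (TBSCl), CC(C)(C)[Si](C)(C)Cl
Why: Imidazole-promoted O-silylation masks the acidic phenol, which would otherwise consume borane and bind the oxazaborolidine in step 2.

Step 2
Reactants: 2 1-[4-(tert-butyldimethylsilyloxy)phenyl]ethan-1-one
Product: 3 (1R)-1-[4-(tert-butyldimethylsilyloxy)phenyl]ethan-1-ol
Conditions: (S)-2-methyl-CBS-oxazaborolidine (10 mol %), BH3·SMe2, THF, −20 to 0 °C; MeOH quench
Reagents that add atoms: none
Why: Corey–Bakshi–Shibata reduction, in which the (S)-oxazaborolidine–borane complex binds the ketone with the aryl group as the large substituent and delivers hydride to the Si face, should give the (R)-carbinol, as it does for acetophenone.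

Step 3
Reactants: 3 (1R)-1-[4-(tert-butyldimethylsilyloxy)phenyl]ethan-1-ol
Product: 4 tert-butyl{4-[(1R)-1-(tert-butyldimethylsilyloxy)ethyl]phenoxy}dimethylsilane
Conditions: TBSCl, imidazole, DMF, rt
Reagents that add atoms: tert-butyldimethylsilyl chloride (TBSCl), CC(C)(C)[Si](C)(C)Cl
Why: O-silylation of the secondary benzylic alcohol protects it for the base, hydride and oxidation steps ahead without touching the stereocentre.

Step 4
Reactants: 4 tert-butyl{4-[(1R)-1-(tert-butyldimethylsilyloxy)ethyl]phenoxy}dimethylsilane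
Product: 5 4-[(1R)-1-(tert-butyldimethylsilyloxy)ethyl]phenol
Conditions: Cs2CO3, DMF–H2O (10:1), rt
Reagents that add atoms: none
Why: Base-mediated hydrolysis cleaves the aryl silyl ether selectively, because phenoxide is by far the better leaving group on silicon, and should leave the secondary alkyl silyl ether in place.

Step 5
Reactants: 5 4-[(1R)-1-(tert-butyldimethylsilyloxy)ethyl]phenol
Product: 7 5-[(1R)-1-(tert-butyldimethylsilyloxy)ethyl]-2-hydroxybenzaldehyde, via salicyl alcohol 6 (not isolated)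
Conditions: MgCl2, Et3N, (CH2O)n, MeCN, reflux; cold 5% aqueous citric acid
Reagents that add atoms: paraformaldehyde (reacts as formaldehyde), C=O
Why: Casnati–Skattebøl ortho-formylation, in which the magnesium phenoxide directs formaldehyde to the free ortho position (para is blocked) and the magnesium salt of salicyl alcohol 6 passes hydride to a second formaldehyde in an Oppenauer-type oxidation.

Step 6
Reactants: 7 5-[(1R)-1-(tert-butyldimethylsilyloxy)ethyl]-2-hydroxybenzaldehyde
Product: 8 2-(tert-butyldimethylsilyloxy)-5-[(1R)-1-(tert-butyldimethylsilyloxy)ethyl]benzaldehyde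
Conditions: TBSCl, imidazole, CH2Cl2, 0 °C to rt
Reagents that add atoms: tert-butyldimethylsilyl chloride (TBSCl), CC(C)(C)[Si](C)(C)Cl
Why: O-silylation of the salicylaldehyde phenol removes the nucleophilic phenoxide that would be allylated by sulfonium salt 13 in step 10 and restores full electrophilicity to the aldehyde.

Step 7
Reactants: 9 (2R,5R)-hexane-2,5-diol
Product: 10 (2R,5R)-hexane-2,5-diyl dimethanesulfonate
Conditions: MsCl, Et3N, CH2Cl2, 0 °C
Reagents that add atoms: methanesulfonyl chloride, CS(=O)(=O)Cl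
Why: Mesylation at oxygen installs two leaving groups and leaves both stereocentres unchanged.

Step 8
Reactants: 10 (2R,5R)-hexane-2,5-diyl dimethanesulfonate
Product: 11 (2S,5S)-2,5-dimethylthiolane
Conditions: Na2S·9H2O, DMSO, rt; distillation
Reagents that add atoms: sodium sulfide (used as Na2S·9H2O), [Na+].[Na+].[S-2]
Why: Two SN2 displacements by sulfur, the second a 5-exo-tet ring closure, invert both centres and so should turn the (2R,5R) series into the C2-symmetric (2S,5S)-thiolane.

Step 9
Reactants: 11 (2S,5S)-2,5-dimethylthiolane; 12 methyl 2-(bromomethyl)acrylate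
Product: 13 (2S,5S)-1-[2-(methoxycarbonyl)prop-2-en-1-yl]-2,5-dimethylthiolan-1-ium bromide
Conditions: acetone, rt, dark; precipitation with Et2O
Reagents that add atoms: none
Why: S-alkylation of the sulfide by the reactive allylic bromide gives the sulfonium salt, and since both lone pairs of the C2-symmetric sulfide are equivalent only one salt can form and sulfur is not a stereocentre.

Step 10
Reactants: 8 2-(tert-butyldimethylsilyloxy)-5-[(1R)-1-(tert-butyldimethylsilyloxy)ethyl]benzaldehyde; 13 (2S,5S)-1-[2-(methoxycarbonyl)prop-2-en-1-yl]-2,5-dimethylthiolan-1-ium bromide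
Product: 18 methyl 2-[(2S,3R)-5-[(1R)-1-(tert-butyldimethylsilyloxy)ethyl]-3-hydroxy-2,3-dihydro-1-benzofuran-2-yl]prop-2-enoate, via sulfonium ylide 14 (not isolated), via anti betaine 15 (not isolated), via trans vinyl oxirane 16 (not isolated), via oxiranyl phenoxide 17 (not isolated)
Conditions: Cs2CO3, MeCN, −20 °C, 13 added slowly; then Bu4NF (1.1 equiv), THF, −20 to 0 °C; aqueous NH4Cl
Reagents that add atoms: none
Why: Cs2CO3 deprotonates 13 at the CH2 next to sulfur to give allylic ylide 14, whose sulfur-bearing carbon adds to the aldehyde of 8 to give anti betaine 15 (C2–C3 bond), and the alkoxide expels thiolane 11 in a 3-exo-tet closure to trans oxirane 16; Bu4NF then cleaves only the aryl silyl ether, and phenoxide 17 attacks the allylic oxirane carbon C2 from the side opposite the leaving oxygen, a 5-endo epoxide opening that forms O1–C2 and closes the dihydrofuran ring. The closest known reactions are the chiral-sulfide ylide epoxidation of aromatic aldehydes with 2-substituted allyl halides, the sulfonium-ylide [4+1] annulation of salicylaldehydes to 2,3-dihydrobenzofuran-3-ols and the fluoride-triggered cyclisation of ortho-silyloxyaryl oxiranes, while the pairing of an ester-bearing allylic ylide on this sulfide with this aldehyde is untested. C3 is set by the aldehyde face that is attacked and C2 by the ylide face: in the ylide the 1-(methoxycarbonyl)vinyl group should point away from the thiolane ring and the methyl group cis to the ylide carbon should block one face, so the (2S,5S)-sulfide is expected to give the (2R,3R)-oxirane, the mirror image of the (S,S)-stilbene oxide known from the benzyl ylide of the (2R,5R)-sulfide. The phenoxide then inverts C2, so the trans oxirane should give the 2,3-trans (2S,3R) product, and a cis isomer would be expected to betray itself by lactonising onto the ester. The step needs carbonyl addition to outrun ylide addition to acrylate units and needs the phenol oxygen kept out of the way until the oxirane exists; the silyl group prevents O-allylation of a phenoxide by 13, and slow addition of 13 at −20 °C keeps the salt scarce. The sense of induction and the trans relation are to be confirmed on the first run.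

Step 11
Reactants: 18 methyl 2-[(2S,3R)-5-[(1R)-1-(tert-butyldimethylsilyloxy)ethyl]-3-hydroxy-2,3-dihydro-1-benzofuran-2-yl]prop-2-enoate
Product: 19 (2S,3R)-5-[(1R)-1-(tert-butyldimethylsilyloxy)ethyl]-2-(3-hydroxyprop-1-en-2-yl)-2,3-dihydro-1-benzofuran-3-ol
Conditions: i-Bu2AlH (3.5 equiv), CH2Cl2, −78 °C; aqueous potassium sodium tartrate
Reagents that add atoms: none
Why: Diisobutylaluminium hydride reduces the conjugated ester by 1,2-addition to the allylic alcohol, and the silyl ether, aryl ether and both stereocentres are inert to it.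

Step 12
Reactants: 19 (2S,3R)-5-[(1R)-1-(tert-butyldimethylsilyloxy)ethyl]-2-(3-hydroxyprop-1-en-2-yl)-2,3-dihydro-1-benzofuran-3-ol
Product: 20 2-[(2S,3R)-5-[(1R)-1-(tert-butyldimethylsilyloxy)ethyl]-3-hydroxy-2,3-dihydro-1-benzofuran-2-yl]prop-2-enal
Conditions: TEMPO (10 mol %), PhI(OAc)2, CH2Cl2, rt
Reagents that add atoms: none
Why: Oxoammonium (TEMPO) oxidation is selective for the primary allylic alcohol over the hindered secondary benzylic one, and the trans arrangement at C2 and C3 keeps the C3 hydroxyl from forming a lactol that could be oxidised further.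

Step 13
Reactants: 20 2-[(2S,3R)-5-[(1R)-1-(tert-butyldimethylsilyloxy)ethyl]-3-hydroxy-2,3-dihydro-1-benzofuran-2-yl]prop-2-enal
Product: 21 (2S,3R)-5-[(1R)-1-(tert-butyldimethylsilyloxy)ethyl]-2-(3-oxoprop-1-en-2-yl)-2,3-dihydro-1-benzofuran-3-yl acetate
Conditions: Ac2O, pyridine, DMAP (5 mol %), CH2Cl2, 0 °C
Reagents that add atoms: acetic anhydride, CC(=O)OC(C)=O
Why: Nucleophile-catalysed acetylation of the only free hydroxyl (C3) proceeds at oxygen with retention, and the low temperature and small DMAP loading limit conjugate addition to the enal.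

Step 14
Reactants: 21 (2S,3R)-5-[(1R)-1-(tert-butyldimethylsilyloxy)ethyl]-2-(3-oxoprop-1-en-2-yl)-2,3-dihydro-1-benzofuran-3-yl acetate
Product: 22 (2S,3R)-5-[(1R)-1-hydroxyethyl]-2-(3-oxoprop-1-en-2-yl)-2,3-dihydro-1-benzofuran-3-yl acetate
Conditions: HF·pyridine, excess pyridine, THF, 0 °C to rt
Reagents that add atoms: none
Why: Fluoride-driven desilylation with pyridine-buffered HF is neither basic enough to attack the acetate or the enal nor acidic enough, when buffered, to ionise the benzylic C–O bonds, so the carbinol should be freed with retention.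

Step 15
Reactants: 22 (2S,3R)-5-[(1R)-1-hydroxyethyl]-2-(3-oxoprop-1-en-2-yl)-2,3-dihydro-1-benzofuran-3-yl acetate
Product: 23 (1R)-1-[(2S,3R)-3-acetoxy-2-(3-oxoprop-1-en-2-yl)-2,3-dihydro-1-benzofuran-5-yl]ethyl (2E)-2-methylbut-2-enoate (CNP0294391.1)
Conditions: tiglic anhydride, Et3N, DMAP, CH2Cl2, rt
Reagents that add atoms: tiglic anhydride, C/C=C(\C)C(=O)OC(=O)/C(C)=C/C
Why: DMAP-catalysed acyl transfer (Steglich-type acylation) esterifies the secondary benzylic alcohol at oxygen with retention, and the E geometry of the tiglate is the stable one and should not change.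

**Compound list**

1 | 4-hydroxyacetophenone | CC(=O)c1ccc(O)cc1 | starting material
2 | 1-[4-(tert-butyldimethylsilyloxy)phenyl]ethan-1-one | CC(=O)c1ccc(O[Si](C)(C)C(C)(C)C)cc1 | intermediate
3 | (1R)-1-[4-(tert-butyldimethylsilyloxy)phenyl]ethan-1-ol | C[C@@H](O)c1ccc(O[Si](C)(C)C(C)(C)C)cc1 | intermediate
4 | tert-butyl{4-[(1R)-1-(tert-butyldimethylsilyloxy)ethyl]phenoxy}dimethylsilane | C[C@@H](O[Si](C)(C)C(C)(C)C)c1ccc(O[Si](C)(C)C(C)(C)C)cc1 | intermediate
5 | 4-[(1R)-1-(tert-butyldimethylsilyloxy)ethyl]phenol | C[C@@H](O[Si](C)(C)C(C)(C)C)c1ccc(O)cc1 | intermediate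
6 | 4-[(1R)-1-(tert-butyldimethylsilyloxy)ethyl]-2-(hydroxymethyl)phenol (magnesium salt in the flask, not isolated) | C[C@@H](O[Si](C)(C)C(C)(C)C)c1ccc(O)c(CO)c1 | intermediate
7 | 5-[(1R)-1-(tert-butyldimethylsilyloxy)ethyl]-2-hydroxybenzaldehyde | C[C@@H](O[Si](C)(C)C(C)(C)C)c1ccc(O)c(C=O)c1 | intermediate
8 | 2-(tert-butyldimethylsilyloxy)-5-[(1R)-1-(tert-butyldimethylsilyloxy)ethyl]benzaldehyde | C[C@@H](O[Si](C)(C)C(C)(C)C)c1ccc(O[Si](C)(C)C(C)(C)C)c(C=O)c1 | intermediate
9 | (2R,5R)-hexane-2,5-diol | C[C@@H](O)CC[C@@H](C)O | starting material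
10 | (2R,5R)-hexane-2,5-diyl dimethanesulfonate | C[C@@H](OS(C)(=O)=O)CC[C@@H](C)OS(C)(=O)=O | intermediate
11 | (2S,5S)-2,5-dimethylthiolane | C[C@H]1CC[C@H](C)S1 | intermediate
12 | methyl 2-(bromomethyl)acrylate | COC(=O)C(=C)CBr | starting material
13 | (2S,5S)-1-[2-(methoxycarbonyl)prop-2-en-1-yl]-2,5-dimethylthiolan-1-ium bromide | C[C@H]1CC[C@H](C)[S+]1CC(=C)C(=O)OC.[Br-] | intermediate
14 | sulfonium ylide of 13, carbanion on the carbon between sulfur and the acrylate (not isolated) | COC(=O)C(=C)[CH-][S+]1[C@@H](C)CC[C@@H]1C | intermediate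
15 | anti betaine: (R)-alkoxide at the former aldehyde carbon, (2S,5S)-thiolanium on the adjacent (S)-carbon that bears the 1-(methoxycarbonyl)vinyl group (not isolated) | COC(=O)C(=C)[C@@H]([C@H]([O-])c1cc([C@@H](C)O[Si](C)(C)C(C)(C)C)ccc1O[Si](C)(C)C(C)(C)C)[S+]1[C@@H](C)CC[C@@H]1C | intermediate
16 | methyl 2-[(2R,3R)-3-{2-(tert-butyldimethylsilyloxy)-5-[(1R)-1-(tert-butyldimethylsilyloxy)ethyl]phenyl}oxiran-2-yl]prop-2-enoate (not isolated) | COC(=O)C(=C)[C@H]1O[C@@H]1c1cc([C@@H](C)O[Si](C)(C)C(C)(C)C)ccc1O[Si](C)(C)C(C)(C)C | intermediate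
17 | 4-[(1R)-1-(tert-butyldimethylsilyloxy)ethyl]-2-{(2R,3R)-3-[1-(methoxycarbonyl)vinyl]oxiran-2-yl}phenolate (not isolated) | COC(=O)C(=C)[C@H]1O[C@@H]1c1cc([C@@H](C)O[Si](C)(C)C(C)(C)C)ccc1[O-] | intermediate
18 | methyl 2-[(2S,3R)-5-[(1R)-1-(tert-butyldimethylsilyloxy)ethyl]-3-hydroxy-2,3-dihydro-1-benzofuran-2-yl]prop-2-enoate | COC(=O)C(=C)[C@@H]1Oc2ccc([C@@H](C)O[Si](C)(C)C(C)(C)C)cc2[C@H]1O | intermediate
19 | (2S,3R)-5-[(1R)-1-(tert-butyldimethylsilyloxy)ethyl]-2-(3-hydroxyprop-1-en-2-yl)-2,3-dihydro-1-benzofuran-3-ol | OCC(=C)[C@@H]1Oc2ccc([C@@H](C)O[Si](C)(C)C(C)(C)C)cc2[C@H]1O | intermediate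
20 | 2-[(2S,3R)-5-[(1R)-1-(tert-butyldimethylsilyloxy)ethyl]-3-hydroxy-2,3-dihydro-1-benzofuran-2-yl]prop-2-enal | O=CC(=C)[C@@H]1Oc2ccc([C@@H](C)O[Si](C)(C)C(C)(C)C)cc2[C@H]1O | intermediate
21 | (2S,3R)-5-[(1R)-1-(tert-butyldimethylsilyloxy)ethyl]-2-(3-oxoprop-1-en-2-yl)-2,3-dihydro-1-benzofuran-3-yl acetate | O=CC(=C)[C@@H]1Oc2ccc([C@@H](C)O[Si](C)(C)C(C)(C)C)cc2[C@H]1OC(C)=O | intermediate
22 | (2S,3R)-5-[(1R)-1-hydroxyethyl]-2-(3-oxoprop-1-en-2-yl)-2,3-dihydro-1-benzofuran-3-yl acetate | O=CC(=C)[C@@H]1Oc2ccc([C@@H](C)O)cc2[C@H]1OC(C)=O | intermediate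
23 | (1R)-1-[(2S,3R)-3-acetoxy-2-(3-oxoprop-1-en-2-yl)-2,3-dihydro-1-benzofuran-5-yl]ethyl (2E)-2-methylbut-2-enoate | C=C(C=O)[C@@H]1Oc2ccc([C@@H](C)OC(=O)/C(C)=C/C)cc2[C@H]1OC(C)=O | target

**Step count and risks**

Total step count: 15. Longest linear sequence: 12 (steps 1–6, then 10–15); the sulfide branch (steps 7–9) joins at step 10.

Steps most likely to fail:

1. Step 10. What may go wrong:
   - the ylide may add to acrylate units (its own salt or the oxirane formed) instead of the aldehyde, giving cyclopropanes and oligomers;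
   - facial or anti/syn selectivity may be poor;
   - after desilylation the phenoxide may add to the acrylate terminus with SN2′ opening of the oxirane, giving a seven-membered ring instead of attack at C2.

   Fallback, setting out from 8 and 11 and coming back at 21: the ylide is stripped of its Michael acceptor and the aldehyde carbon is introduced afterwards. Thiolane 11 is alkylated with 3-bromo-2-methylpropene to (2S,5S)-2,5-dimethyl-1-(2-methylprop-2-en-1-yl)thiolan-1-ium bromide F1. With Cs2CO3 in MeCN, F1 and 8 should give, by the well-established 2-methylallyl ylide epoxidation, tert-butyl{4-[(1R)-1-(tert-butyldimethylsilyloxy)ethyl]-2-[(2R,3R)-3-(prop-1-en-2-yl)oxiran-2-yl]phenoxy}dimethylsilane F2. Bu4NF then closes this oxirane, which has no SN2′ outlet, to (2S,3R)-5-[(1R)-1-(tert-butyldimethylsilyloxy)ethyl]-2-(prop-1-en-2-yl)-2,3-dihydro-1-benzofuran-3-ol F3. Ac2O and pyridine give (2S,3R)-5-[(1R)-1-(tert-butyldimethylsilyloxy)ethyl]-2-(prop-1-en-2-yl)-2,3-dihydro-1-benzofuran-3-yl acetate F4. SeO2 in dioxane oxidises the allylic methyl group to the enal, with TEMPO/PhI(OAc)2 finishing any allylic alcohol, which gives 21.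

2. Step 14. What may go wrong: the para-alkoxybenzylic C–O bond may ionise under HF (loss of configuration or elimination to the styrene), the C3 acetate may be lost with aromatisation to the benzofuran, or fluoride may damage the enal.

   Fallback, setting out from 19 and coming back at 23: both acylations and the desilylation are moved ahead of the oxidation, so that no enal is present when fluoride and DMAP are used. Diol 19 with Ac2O, pyridine and DMAP gives 2-[(2S,3R)-3-acetoxy-5-[(1R)-1-(tert-butyldimethylsilyloxy)ethyl]-2,3-dihydro-1-benzofuran-2-yl]prop-2-en-1-yl acetate F5. Bu4NF buffered with AcOH gives 2-[(2S,3R)-3-acetoxy-5-[(1R)-1-hydroxyethyl]-2,3-dihydro-1-benzofuran-2-yl]prop-2-en-1-yl acetate F6. Tiglic anhydride and DMAP give (1R)-1-[(2S,3R)-3-acetoxy-2-(3-acetoxyprop-1-en-2-yl)-2,3-dihydro-1-benzofuran-5-yl]ethyl (2E)-2-methylbut-2-enoate F7. Candida antarctica lipase B in buffered MTBE cleaves the primary allylic acetate selectively to (1R)-1-[(2S,3R)-3-acetoxy-2-(3-hydroxyprop-1-en-2-yl)-2,3-dihydro-1-benzofuran-5-yl]ethyl (2E)-2-methylbut-2-enoate F8. TEMPO/PhI(OAc)2 then gives 23.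

3. Step 5. What may go wrong: the hot magnesium phenoxide may expel the para benzylic silanolate through a para-quinone methide, or the reaction may stop at the hydroxymethyl stage.

   Fallback, setting out from 5 and coming back at 7: the formyl carbon is brought in by halogen–metal exchange instead of formaldehyde. NBS in MeCN at 0 °C brominates the free ortho position to 2-bromo-4-[(1R)-1-(tert-butyldimethylsilyloxy)ethyl]phenol F9. n-BuLi (2.2 equiv) in THF at −78 °C forms the lithio phenoxide, and DMF followed by mild acidic work-up gives 7.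

**Further compounds**

F1 | step 10 | (2S,5S)-2,5-dimethyl-1-(2-methylprop-2-en-1-yl)thiolan-1-ium bromide | C[C@H]1CC[C@H](C)[S+]1CC(C)=C.[Br-]
F2 | step 10 | tert-butyl{4-[(1R)-1-(tert-butyldimethylsilyloxy)ethyl]-2-[(2R,3R)-3-(prop-1-en-2-yl)oxiran-2-yl]phenoxy}dimethylsilane | CC(=C)[C@H]1O[C@@H]1c1cc([C@@H](C)O[Si](C)(C)C(C)(C)C)ccc1O[Si](C)(C)C(C)(C)C
F3 | step 10 | (2S,3R)-5-[(1R)-1-(tert-butyldimethylsilyloxy)ethyl]-2-(prop-1-en-2-yl)-2,3-dihydro-1-benzofuran-3-ol | CC(=C)[C@@H]1Oc2ccc([C@@H](C)O[Si](C)(C)C(C)(C)C)cc2[C@H]1O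
F4 | step 10 | (2S,3R)-5-[(1R)-1-(tert-butyldimethylsilyloxy)ethyl]-2-(prop-1-en-2-yl)-2,3-dihydro-1-benzofuran-3-yl acetate | CC(=C)[C@@H]1Oc2ccc([C@@H](C)O[Si](C)(C)C(C)(C)C)cc2[C@H]1OC(C)=O
F5 | step 14 | 2-[(2S,3R)-3-acetoxy-5-[(1R)-1-(tert-butyldimethylsilyloxy)ethyl]-2,3-dihydro-1-benzofuran-2-yl]prop-2-en-1-yl acetate | CC(=O)OCC(=C)[C@@H]1Oc2ccc([C@@H](C)O[Si](C)(C)C(C)(C)C)cc2[C@H]1OC(C)=O
F6 | step 14 | 2-[(2S,3R)-3-acetoxy-5-[(1R)-1-hydroxyethyl]-2,3-dihydro-1-benzofuran-2-yl]prop-2-en-1-yl acetate | CC(=O)OCC(=C)[C@@H]1Oc2ccc([C@@H](C)O)cc2[C@H]1OC(C)=O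
F7 | step 14 | (1R)-1-[(2S,3R)-3-acetoxy-2-(3-acetoxyprop-1-en-2-yl)-2,3-dihydro-1-benzofuran-5-yl]ethyl (2E)-2-methylbut-2-enoate | CC(=O)OCC(=C)[C@@H]1Oc2ccc([C@@H](C)OC(=O)/C(C)=C/C)cc2[C@H]1OC(C)=O
F8 | step 14 | (1R)-1-[(2S,3R)-3-acetoxy-2-(3-hydroxyprop-1-en-2-yl)-2,3-dihydro-1-benzofuran-5-yl]ethyl (2E)-2-methylbut-2-enoate | OCC(=C)[C@@H]1Oc2ccc([C@@H](C)OC(=O)/C(C)=C/C)cc2[C@H]1OC(C)=O
F9 | step 5 | 2-bromo-4-[(1R)-1-(tert-butyldimethylsilyloxy)ethyl]phenol | C[C@@H](O[Si](C)(C)C(C)(C)C)c1ccc(O)c(Br)c1
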